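**Strategy.** The chain is cut at C11=C12 and C11'=C12' into two C15 phosphonium salts and the C10 trienedial. The oxygenated cyclohexene ring (C1–C6) is built as a five-membered ring: its C3–O/C4/C5=C6 homoallyl ester pattern is read as an opened cyclopropylcarbinyl cation. In the key step a tertiary dienyl carbinol at C6 of a 1,3,3-trimethylbicyclo[3.1.0]hexane (cyclopentane C6–C1–C2–C3–C5 fused to cyclopropane C3–C4–C5) is ionised; myristic acid opens the C3–C5 bond with inversion, so the ring expansion to the cyclohexene, the C5=C6 bond, the C3 stereocentre and the myristate arise in one operation.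

Key step: step 7

Remark: carotenoid numbering is used in the discussion (C1–C6 ring and C7–C15 chain; primed numbers for the half with the C4'=C5' ring). (R)-α-Ionone 13 is assumed to be purchasable as a single enantiomer. Where a step forms or equilibrates a chain double bond, the E isomer drawn is the one carried on.

Step 1
Reactants: 1 2-methylcyclopent-2-en-1-one
Product: 2 (1R)-2-methylcyclopent-2-en-1-ol
Conditions: (S)-Me-CBS (10 mol%), catecholborane (1.5 equiv), toluene, −78 °C; aq. NaOH work-up
Reagents that add atoms: none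
Why: Corey–Bakshi–Shibata reduction, in which the α-methylvinyl arm of the enone acts as the large group so that the (S)-oxazaborolidine should give the (R)-carbinol, the centre from which all stereochemistry of this half is relayed.

Step 2
Reactants: 2 (1R)-2-methylcyclopent-2-en-1-ol
Product: 3 (1S,2R,5R)-1-methylbicyclo[3.1.0]hexan-2-ol
Conditions: Et2Zn (2.2 equiv), CH2I2 (4.4 equiv), CH2Cl2, 0 °C → rt
Reagents that add atoms: diiodomethane, ICI
Why: Hydroxyl-directed Simmons–Smith cyclopropanation (Furukawa variant), in which the zinc alkoxide delivers the methylene to the alkene face syn to oxygen and so sets both ring-fusion centres relative to the carbinol.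

Step 3
Reactants: 3 (1S,2R,5R)-1-methylbicyclo[3.1.0]hexan-2-ol
Product: 4 (1S,5R)-1-methylbicyclo[3.1.0]hexan-2-one
Conditions: Dess–Martin periodinane, NaHCO3, CH2Cl2, 0 °C → rt
Reagents that add atoms: none
Why: Dess–Martin oxidation of the secondary alcohol under buffered conditions; the ring-fusion centres (one quaternary, one not enolisable) cannot epimerise.

Step 4
Reactants: 4 (1S,5R)-1-methylbicyclo[3.1.0]hexan-2-one
Product: 6 (1S,5S)-1,3,3-trimethylbicyclo[3.1.0]hexan-2-one, via monomethyl ketone 5 (not isolated)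
Conditions: LDA (1.1 equiv), THF, −78 °C, then MeI; second charge of LDA (1.2 equiv), −78 °C, then MeI, → 0 °C
Reagents that add atoms: iodomethane, CI
Why: Ketone enolate alkylation in which C3 of the bicycle is the only enolisable position, so two successive LDA/MeI cycles can only build the gem-dimethyl group and leave the cyclopropane centres untouched.

Step 5
Reactants: 6 (1S,5S)-1,3,3-trimethylbicyclo[3.1.0]hexan-2-one; 7 (2E)-3-methylpent-2-en-4-yn-1-ol
Product: 9 bicyclic enyne diol, via dilithio enynolate 8 (not isolated)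
Conditions: 7 (1.3 equiv), n-BuLi (2.6 equiv), THF, −78 → 0 °C; then 6, 0 °C → rt; aq. NH4Cl
Reagents that add atoms: none
Why: 1,2-Addition of a lithium acetylide to a non-enolisable, fenchone-like ketone, expected anti to the cyclopropane methylene; the configuration of the new carbinol carbon is immaterial because it becomes sp2 in step 7.

Step 6
Reactants: 9 bicyclic enyne diol
Product: 10 (1S,2R,5S)-2-[(1E,3E)-5-hydroxy-3-methylpenta-1,3-dien-1-yl]-1,3,3-trimethylbicyclo[3.1.0]hexan-2-ol
Conditions: Red-Al (3 equiv), THF, 0 °C → rt; Rochelle salt work-up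
Reagents that add atoms: none
Why: Alkoxide-directed trans-hydroalumination of the propargylic alcohol with Red-Al and protonolysis should give the (E)-C7=C8 alkene, while the (E)-trisubstituted alkene and the cyclopropane are inert.

Step 7
Reactants: 10 (1S,2R,5S)-2-[(1E,3E)-5-hydroxy-3-methylpenta-1,3-dien-1-yl]-1,3,3-trimethylbicyclo[3.1.0]hexan-2-ol
Product: 11 (1R)-4-[(1E,3E)-5-hydroxy-3-methylpenta-1,3-dien-1-yl]-3,5,5-trimethylcyclohex-3-en-1-yl tetradecanoate
Conditions: myristic acid (5 equiv), camphorsulfonic acid (5 mol%), 4 Å molecular sieves, CH2Cl2, −20 → 0 °C; Et3N quench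
Reagents that add atoms: tetradecanoic acid (myristic acid), CCCCCCCCCCCCCC(=O)O
Why: Acid-catalysed loss of water from the tertiary C6 carbinol gives a cation that is both pentadienylic (C6/C8/C10) and cyclopropylcarbinylic, and myristic acid attacks the secondary cyclopropane carbon C3 (C5 of the bicycle) from the side opposite the C3–C5 bond while that bond breaks and C5=C6 forms, so the cyclopropane CH2 (C4) is inserted and the cyclopentane C6–C1–C2–C3–C5 becomes the cyclohexene C1–C6. The closest known reaction type is the cyclopropylcarbinyl-to-homoallyl rearrangement in its ring-expanding form (acetolysis of i-steroids to 3β-acyloxy-Δ5-steroids, thujan-4-ol to p-menth-1-en-4-ol, Julia olefin synthesis). No ring is closed: the zero-atom bridge C3–C5 is cleaved, which merges the three- and five-membered rings into the six-membered one. The new stereocentre C3 is set stereospecifically by inversion at the cyclopropane carbon, which should give 3R, and the carbinol configuration at C6 is lost without consequence. The step needs opening at the secondary C3 rather than the primary C4, which the better charge stabilisation at the more substituted carbon secures as in i-steroids, and final capture at C3 rather than C6/C8/C10, which is secured because allylic myristates formed there re-ionise whereas the homoallylic ester does not. Ionisation of the primary C11 alcohol should be far slower than that of the doubly stabilised tertiary carbinol, and partial esterification there would be harmless because step 8 converts both forms.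

Step 8
Reactants: 11 (1R)-4-[(1E,3E)-5-hydroxy-3-methylpenta-1,3-dien-1-yl]-3,5,5-trimethylcyclohex-3-en-1-yl tetradecanoate
Product: 12 {(2E,4E)-3-methyl-5-[(4R)-2,6,6-trimethyl-4-(tetradecanoyloxy)cyclohex-1-en-1-yl]penta-2,4-dien-1-yl}triphenylphosphonium bromide
Conditions: PPh3·HBr (1.05 equiv), CH2Cl2, 0 °C → rt; crystallisation
Reagents that add atoms: triphenylphosphine hydrobromide, [Br-].c1ccc(cc1)[PH+](c1ccccc1)c1ccccc1
Why: SN1-type substitution of the primary trienylic alcohol by triphenylphosphine, as in the retinol-to-retinylphosphonium conversion; the homoallylic ester is inert and the (9E) salt is purified by crystallisation.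

Step 9
Reactants: 13 (R)-α-ionone
Product: 14 (4E)-3-methyl-5-[(1R)-2,6,6-trimethylcyclohex-2-en-1-yl]penta-1,4-dien-3-ol (both C3 epimers)
Conditions: vinylmagnesium bromide (1.3 equiv), THF, −20 → 0 °C; aq. NH4Cl
Reagents that add atoms: vinylmagnesium bromide, C=C[Mg]Br
Why: Grignard 1,2-addition to the methyl ketone (the vinyl-ionol synthesis); the new carbinol centre forms without control, which is harmless because it becomes sp2 in step 13, and C6' is not touched at low temperature.

Step 10
Reactants: 14 (4E)-3-methyl-5-[(1R)-2,6,6-trimethylcyclohex-2-en-1-yl]penta-1,4-dien-3-ol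
Product: 15 (4R)-4-[(1E)-3-hydroxy-3-methylpenta-1,4-dien-1-yl]-3,5,5-trimethylcyclohex-2-en-1-one
Conditions: Rh2(cap)4 (1 mol%), t-BuOOH (70% aq., 5 equiv), K2CO3, CH2Cl2, rt
Reagents that add atoms: tert-butyl hydroperoxide, CC(C)(C)OO
Why: Radical allylic C–H oxidation with the dirhodium caprolactamate/TBHP system, in which the ring CH2 at C3' is the only unhindered secondary allylic position, the tertiary alcohol has no oxidisable C–H and the bis-allylic C6'–H is shielded by its quaternary and methyl-bearing neighbours.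

Step 11
Reactants: 15 (4R)-4-[(1E)-3-hydroxy-3-methylpenta-1,4-dien-1-yl]-3,5,5-trimethylcyclohex-2-en-1-one
Product: 16 (1R,4R)-4-[(1E)-3-hydroxy-3-methylpenta-1,4-dien-1-yl]-3,5,5-trimethylcyclohex-2-en-1-ol
Conditions: (S)-Me-CBS (20 mol%), catecholborane (2.5 equiv), toluene, −78 °C; aq. NaOH work-up
Reagents that add atoms: none
Why: Corey–Bakshi–Shibata reduction under reagent control with catecholborane (which should not hydroborate the alkenes at −78 °C), in which the ring alkenyl arm acts as the large group so that the (S)-catalyst should give the (3'R) alcohol, trans to the C6' side chain.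

Step 12
Reactants: 16 (1R,4R)-4-[(1E)-3-hydroxy-3-methylpenta-1,4-dien-1-yl]-3,5,5-trimethylcyclohex-2-en-1-ol
Product: 17 (1R,4R)-4-[(1E)-3-hydroxy-3-methylpenta-1,4-dien-1-yl]-3,5,5-trimethylcyclohex-2-en-1-yl tetradecanoate
Conditions: tetradecanoyl chloride (1.1 equiv), pyridine, DMAP (5 mol%), CH2Cl2, 0 °C
Reagents that add atoms: tetradecanoyl chloride, CCCCCCCCCCCCCC(=O)Cl
Why: DMAP-catalysed acylation of the secondary allylic alcohol with retention at C3'; the tertiary bis-allylic alcohol does not react under these conditions.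

Step 13
Reactants: 17 (1R,4R)-4-[(1E)-3-hydroxy-3-methylpenta-1,4-dien-1-yl]-3,5,5-trimethylcyclohex-2-en-1-yl tetradecanoate
Product: 18 {(2E,4E)-3-methyl-5-[(1R,4R)-2,6,6-trimethyl-4-(tetradecanoyloxy)cyclohex-2-en-1-yl]penta-2,4-dien-1-yl}triphenylphosphonium bromide
Conditions: PPh3·HBr (1.05 equiv), CH2Cl2, 0 °C → rt; crystallisation
Reagents that add atoms: triphenylphosphine hydrobromide, [Br-].c1ccc(cc1)[PH+](c1ccccc1)c1ccccc1
Why: Ionisation of the tertiary bis-allylic alcohol and capture of the allyl cation by triphenylphosphine at the unsubstituted terminus (the vinyl-ionol to C15 Wittig salt reaction); the secondary allylic ester and the C6' centre should survive the buffered acid at 0 °C, and the (9'E) salt is enriched by crystallisation.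

Step 14
Reactants: 18 ε-type C15 phosphonium bromide; 19 (2E,4E,6E)-2,7-dimethylocta-2,4,6-trienedial
Product: 21 all-E C25 apo-aldehyde myristate, via ylide 20 (not isolated)
Conditions: NaHMDS (1.0 equiv), THF, −78 °C; ylide added to 19 (3 equiv), THF, −78 → 0 °C; then I2 (1 mol%), CH2Cl2, rt
Reagents that add atoms: none
Why: Wittig olefination of the more electrophilic dialdehyde, used in excess with inverse addition so that mono-olefination dominates; the non-nucleophilic base spares the ester and iodine-catalysed equilibration converts the 11'Z isomer into the all-E aldehyde.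

Step 15
Reactants: 12 β-type C15 phosphonium bromide; 21 all-E C25 apo-aldehyde myristate
Product: 23 lutein dimyristate, via ylide 22 (not isolated)
Conditions: NaHMDS (1.05 equiv), THF, −78 °C; then 21, −78 °C → rt; then n-heptane, reflux (Z → E), crystallisation
Reagents that add atoms: none
Why: Wittig olefination that forms C11=C12 and completes the C40 chain; thermal equilibration drives the 11Z isomer to the all-E compound, and no stereocentre or ester is exposed to a nucleophilic base.

**Compound list**

1 | 2-methylcyclopent-2-en-1-one | CC1=CCCC1=O | starting material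
2 | (1R)-2-methylcyclopent-2-en-1-ol | O[C@@H]1CCC=C1C | intermediate
3 | (1S,2R,5R)-1-methylbicyclo[3.1.0]hexan-2-ol | O[C@@H]1CC[C@@H]2C[C@]12C | intermediate
4 | (1S,5R)-1-methylbicyclo[3.1.0]hexan-2-one | O=C1CC[C@@H]2C[C@]12C | intermediate
5 | (1S,5R)-1,3-dimethylbicyclo[3.1.0]hexan-2-one (C3 epimers, not isolated) | O=C1C(C)C[C@@H]2C[C@]12C | intermediate
6 | (1S,5S)-1,3,3-trimethylbicyclo[3.1.0]hexan-2-one | O=C1C(C)(C)C[C@@H]2C[C@]12C | intermediate
7 | (2E)-3-methylpent-2-en-4-yn-1-ol | C#C/C(C)=C/CO | starting material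
8 | dilithium salt of 7 (lithium alkoxide and lithium acetylide, not isolated) | [Li]C#C/C(C)=C/CO[Li] | intermediate
9 | (1S,2R,5S)-2-[(3E)-5-hydroxy-3-methylpent-3-en-1-yn-1-yl]-1,3,3-trimethylbicyclo[3.1.0]hexan-2-ol (drawn as the epimer from attack anti to the cyclopropane CH2; the C2 configuration is immaterial) | O[C@]1(C#C/C(C)=C/CO)C(C)(C)C[C@@H]2C[C@]12C | intermediate
10 | (1S,2R,5S)-2-[(1E,3E)-5-hydroxy-3-methylpenta-1,3-dien-1-yl]-1,3,3-trimethylbicyclo[3.1.0]hexan-2-ol | O[C@]1(/C=C/C(C)=C/CO)C(C)(C)C[C@@H]2C[C@]12C | intermediate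
11 | (1R)-4-[(1E,3E)-5-hydroxy-3-methylpenta-1,3-dien-1-yl]-3,5,5-trimethylcyclohex-3-en-1-yl tetradecanoate | CCCCCCCCCCCCCC(=O)O[C@@H]1CC(C)=C(/C=C/C(C)=C/CO)C(C)(C)C1 | intermediate
12 | {(2E,4E)-3-methyl-5-[(4R)-2,6,6-trimethyl-4-(tetradecanoyloxy)cyclohex-1-en-1-yl]penta-2,4-dien-1-yl}triphenylphosphonium bromide | CCCCCCCCCCCCCC(=O)O[C@@H]1CC(C)=C(/C=C/C(C)=C/C[P+](c2ccccc2)(c2ccccc2)c2ccccc2)C(C)(C)C1.[Br-] | intermediate
13 | (R)-α-ionone, (3E)-4-[(1R)-2,6,6-trimethylcyclohex-2-en-1-yl]but-3-en-2-one | CC(=O)/C=C/[C@H]1C(C)=CCCC1(C)C | starting material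
14 | (4E)-3-methyl-5-[(1R)-2,6,6-trimethylcyclohex-2-en-1-yl]penta-1,4-dien-3-ol (both C3 epimers) | C=CC(C)(O)/C=C/[C@H]1C(C)=CCCC1(C)C | intermediate
15 | (4R)-4-[(1E)-3-hydroxy-3-methylpenta-1,4-dien-1-yl]-3,5,5-trimethylcyclohex-2-en-1-one (both carbinol epimers) | C=CC(C)(O)/C=C/[C@H]1C(C)=CC(=O)CC1(C)C | intermediate
16 | (1R,4R)-4-[(1E)-3-hydroxy-3-methylpenta-1,4-dien-1-yl]-3,5,5-trimethylcyclohex-2-en-1-ol (both tertiary carbinol epimers) | C=CC(C)(O)/C=C/[C@H]1C(C)=C[C@H](O)CC1(C)C | intermediate
17 | (1R,4R)-4-[(1E)-3-hydroxy-3-methylpenta-1,4-dien-1-yl]-3,5,5-trimethylcyclohex-2-en-1-yl tetradecanoate (both tertiary carbinol epimers) | C=CC(C)(O)/C=C/[C@H]1C(C)=C[C@H](OC(=O)CCCCCCCCCCCCC)CC1(C)C | intermediate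
18 | {(2E,4E)-3-methyl-5-[(1R,4R)-2,6,6-trimethyl-4-(tetradecanoyloxy)cyclohex-2-en-1-yl]penta-2,4-dien-1-yl}triphenylphosphonium bromide | c1ccc(cc1)[P+](c1ccccc1)(c1ccccc1)C/C=C(C)/C=C/[C@H]1C(C)=C[C@H](OC(=O)CCCCCCCCCCCCC)CC1(C)C.[Br-] | intermediate
19 | (2E,4E,6E)-2,7-dimethylocta-2,4,6-trienedial | O=C/C(C)=C/C=C/C=C(C)/C=O | starting material
20 | phosphorus ylide of 18 (not isolated) | c1ccc(cc1)P(c1ccccc1)(c1ccccc1)=C/C=C(C)/C=C/[C@H]1C(C)=C[C@H](OC(=O)CCCCCCCCCCCCC)CC1(C)C | intermediate
21 | (2E,4E,6E,8E,10E,12E)-2,7,11-trimethyl-13-[(1R,4R)-2,6,6-trimethyl-4-(tetradecanoyloxy)cyclohex-2-en-1-yl]trideca-2,4,6,8,10,12-hexaenal | O=C/C(C)=C/C=C/C=C(C)/C=C/C=C(C)/C=C/[C@H]1C(C)=C[C@H](OC(=O)CCCCCCCCCCCCC)CC1(C)C | intermediate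
22 | phosphorus ylide of 12 (not isolated) | CCCCCCCCCCCCCC(=O)O[C@@H]1CC(C)=C(/C=C/C(C)=C/C=P(c2ccccc2)(c2ccccc2)c2ccccc2)C(C)(C)C1 | intermediate
23 | lutein dimyristate, (3R,3'R,6'R)-β,ε-carotene-3,3'-diyl ditetradecanoate | CCCCCCCCCCCCCC(=O)O[C@@H]1CC(C)=C(/C=C/C(C)=C/C=C/C(C)=C/C=C/C=C(C)/C=C/C=C(C)/C=C/[C@H]2C(C)=C[C@H](OC(=O)CCCCCCCCCCCCC)CC2(C)C)C(C)(C)C1 | target

**Step count.** Total: 15 steps. Longest linear sequence: 9 steps (steps 1–8 and 15); the other branch has 7 (steps 9–15).

**Steps most likely to fail**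

1. Step 7. The delocalised cation may be captured and held at C8/C10, or the free primary allylic alcohol end may react (hydride shift from C11 to C10, or ionisation of the trienyl alcohol in the product) before the cyclopropane is opened. Fallback: starting from 10, the primary alcohol is acylated selectively with tetradecanoyl chloride (1.0 equiv, 2,4,6-collidine, CH2Cl2, −40 °C) to give the C11 myristate of the bicyclic carbinol F1, whose ester oxygen can stabilise charge at C10 as an acyloxonium ion instead of allowing hydride loss. The acid-induced ring expansion with myristic acid then gives the ring-expanded bis-myristate F2, and triphenylphosphine hydrobromide displaces the allylic C11 myristate, as it does with retinyl esters, to return to 12.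

2. Step 10. Hydrogen abstraction at the bis-allylic C6'–H, or peroxyl-radical attack on the divinyl carbinol unit, may compete with oxidation at C3'. Fallback: starting from 13, chemical C–H oxidation is replaced by a whole-cell microbial (Streptomyces cytochrome P450) hydroxylation, a biotransformation known to hydroxylate α-ionone at C3 trans to the side chain, which gives (3R,6R)-3-hydroxy-α-ionone F3 directly. Vinylmagnesium bromide (2.3 equiv, THF, −20 °C) then returns to 16, so steps 10 and 11 are bypassed.

3. Step 11. The substrate's own facial bias (hydride approach anti to the axial methyl on C1') may override the catalyst and give mainly the cis (3'S) alcohol. Fallback: starting from 15, the ketone is reduced under substrate control (NaBH4, CeCl3, MeOH, −40 °C, or L-Selectride) to the cis diol F4. The secondary alcohol is then inverted and esterified in one Mitsunobu reaction with tetradecanoic acid (PPh3, DIAD, THF, 0 °C; the tertiary alcohol is inert), which returns to 17.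

**Further compounds**

F1 | step 7 | (2E,4E)-5-[(1S,2R,5S)-2-hydroxy-1,3,3-trimethylbicyclo[3.1.0]hexan-2-yl]-3-methylpenta-2,4-dien-1-yl tetradecanoate | O[C@]1(/C=C/C(C)=C/COC(=O)CCCCCCCCCCCCC)C(C)(C)C[C@@H]2C[C@]12C
F2 | step 7 | (2E,4E)-3-methyl-5-[(4R)-2,6,6-trimethyl-4-(tetradecanoyloxy)cyclohex-1-en-1-yl]penta-2,4-dien-1-yl tetradecanoate | CCCCCCCCCCCCCC(=O)O[C@@H]1CC(C)=C(/C=C/C(C)=C/COC(=O)CCCCCCCCCCCCC)C(C)(C)C1
F3 | step 10 | (3E)-4-[(1R,4R)-4-hydroxy-2,6,6-trimethylcyclohex-2-en-1-yl]but-3-en-2-one | CC(=O)/C=C/[C@H]1C(C)=C[C@H](O)CC1(C)C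
F4 | step 11 | (1S,4R)-4-[(1E)-3-hydroxy-3-methylpenta-1,4-dien-1-yl]-3,5,5-trimethylcyclohex-2-en-1-ol | C=CC(C)(O)/C=C/[C@H]1C(C)=C[C@@H](O)CC1(C)C
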